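**Retrosynthetic overview**
1. Target ⇐ two late functional-group steps: Baylis–Hillman hydroxymethylation of a C8 acrylate ester and SeO2 hydroxylation of the C5 isopropenyl group (C15).
2. The only ring (cyclohexane C5–C10) is closed by the C7–C8 bond: the SmI2 ketyl of a C8 aldehyde (carbonyl carbon used as a nucleophile) adds to the β-carbon C7 of a 2-(acetoxymethyl)enoate, and loss of acetate gives the α-methylene ester directly.
3. That acyclic enoate ⇐ Pd-catalysed 1,4-acetolysis of a vinyl epoxide ⇐ aldehyde 7 + sulfonium ylide from methyl 2-(bromomethyl)acrylate (Felkin control sets C6); the C8 aldehyde ⇐ terminal alkyne by anti-Markovnikov hydration.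
4. C5/C10 ⇐ enantioselective boron-mediated Ireland–Claisen rearrangement of the ester of (Z)-3-methylpent-2-en-4-yn-1-ol and 3-methylbut-3-enoic acid.
5. Bond order: C5–C10 (step 2), C6–C7 (step 4), ring closure C7–C8 (step 7); no other ring is formed.

Locants: elemane numbering is used in the Why lines. Ring = C5–C10; C10 is quaternary (methyl C14, vinyl C1/C2); C8 carries the acyloxy group; C7 carries the acrylate C11(=C13)C12; C6 is the free carbinol; C5 carries C4(=C3)C15.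

Assumption: the (S,S)-bromoborane is taken to deliver the (2S,3S)-acid 5; if the sense of induction is the opposite, the (R,R)-reagent is used and nothing else changes.

**Step 1**
Reactants: 1 (2Z)-3-methylpent-2-en-4-yn-1-ol; 2 3-methylbut-3-enoic acid
Product: 3 (2Z)-3-methylpent-2-en-4-yn-1-yl 3-methylbut-3-enoate
Conditions: PPh3, DIAD, THF, 0 °C → rt
Reagents that add atoms: none
Why: Mitsunobu esterification joins the primary allylic alcohol and the acid under neutral conditions, so neither the (Z)-enyne nor the β,γ-unsaturated acid isomerises, and no stereocentre is formed.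

**Step 2**
Reactants: 3 (2Z)-3-methylpent-2-en-4-yn-1-yl 3-methylbut-3-enoate
Product: 5 (2S,3S)-3-ethenyl-3-methyl-2-(prop-1-en-2-yl)pent-4-ynoic acid, via boron ketene acetal 4 (not isolated)
Conditions: (4S,5S)-2-bromo-1,3-bis{[3,5-bis(trifluoromethyl)phenyl]sulfonyl}-4,5-diphenyl-1,3,2-diazaborolidine (1.2 equiv), iPr2NEt, CH2Cl2, −78 °C, then −20 → 4 °C; aqueous work-up
Reagents that add atoms: none
Why: Enantioselective boron-mediated Ireland–Claisen rearrangement, in which soft enolisation gives the ketene acetal with the boryloxy group cis to the isopropenyl group, the chair transition state (isopropenyl pseudo-equatorial, the small ethynyl group of the Z-alkene pseudo-axial) fixes the C5/C10 relative configuration, and the C2-symmetric diazaborolidine selects the enolate face and so the absolute configuration.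

**Step 3**
Reactants: 5 (2S,3S)-3-ethenyl-3-methyl-2-(prop-1-en-2-yl)pent-4-ynoic acid
Product: 7 (2S,3S)-3-ethenyl-3-methyl-2-(prop-1-en-2-yl)pent-4-ynal, via trimethylsilyl ester 6 (not isolated)
Conditions: Me3SiCl, Et3N, CH2Cl2, 0 °C; then iBu2AlH, −78 °C; aq. potassium sodium tartrate
Reagents that add atoms: none
Why: One-pot acid-to-aldehyde reduction through the silyl ester, whose tetrahedral O-silyl O-aluminium acetal survives at −78 °C and collapses only on work-up, so the epimerisable α-stereocentre C5 is untouched.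

**Step 4**
Reactants: 7 (2S,3S)-3-ethenyl-3-methyl-2-(prop-1-en-2-yl)pent-4-ynal; 8 methyl 2-(bromomethyl)prop-2-enoate
Product: 10 methyl 2-{(2R,3R)-3-[(3S,4S)-4-ethenyl-2,4-dimethylhex-1-en-5-yn-3-yl]oxiran-2-yl}prop-2-enoate (trans-epoxide; any cis isomer, epimeric only at the acrylate-bearing oxirane carbon, converges in step 5), via sulfonium bromide 9 (not isolated)
Conditions: tetrahydrothiophene (1.2 equiv), Cs2CO3, MeCN, 0 °C → rt
Reagents that add atoms: none
Why: Corey–Chaykovsky epoxidation with the allylic sulfonium ylide made in situ from 8, in which the ylide adds to the aldehyde anti to the quaternary C10 group (Felkin–Anh) and so sets C6, while the configuration of the second oxirane carbon (C7) does not matter because step 5 erases it.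

**Step 5**
Reactants: 10 methyl 2-{(2R,3R)-3-[(3S,4S)-4-ethenyl-2,4-dimethylhex-1-en-5-yn-3-yl]oxiran-2-yl}prop-2-enoate
Product: 12 methyl (2E,4S,5S,6S)-2-(acetoxymethyl)-6-ethenyl-6-methyl-5-(prop-1-en-2-yl)-4-[(triethylsilyl)oxy]oct-2-en-7-ynoate, via hydroxy acetate 11 (not isolated)
Conditions: Pd(PPh3)4 (3 mol %), AcOH, THF, 0 °C → rt; then Et3SiCl, imidazole
Reagents that add atoms: acetic acid, CC(=O)O; chlorotriethylsilane, CC[Si](Cl)(CC)CC
Why: Tsuji–Trost opening of the vinyl epoxide, in which zerovalent palladium ionises the allylic C7–O bond and acetate attacks the unsubstituted π-allyl terminus C13 (1,4-addition) so the C6–O bond and its configuration are retained, followed by silylation of the freed C6 hydroxyl in the same flask.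

**Step 6**
Reactants: 12 methyl (2E,4S,5S,6S)-2-(acetoxymethyl)-6-ethenyl-6-methyl-5-(prop-1-en-2-yl)-4-[(triethylsilyl)oxy]oct-2-en-7-ynoate
Product: 13 methyl (2E,4S,5S,6S)-2-(acetoxymethyl)-6-ethenyl-6-methyl-8-oxo-5-(prop-1-en-2-yl)-4-[(triethylsilyl)oxy]oct-2-enoate
Conditions: CpRu(MeCN)3PF6 (5 mol %), 5,5′-bis(trifluoromethyl)-2,2′-bipyridine (5 mol %), H2O, NMP, 25–50 °C
Reagents that add atoms: water, O
Why: Ruthenium-catalysed anti-Markovnikov hydration of the terminal alkyne (through a ruthenium vinylidene) gives the C8 aldehyde and leaves the alkenes, the allylic acetate and the silyl ether alone, and it is run only after the C6 hydroxyl is capped so that no lactol can form.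

**Step 7**
Reactants: 13 methyl (2E,4S,5S,6S)-2-(acetoxymethyl)-6-ethenyl-6-methyl-8-oxo-5-(prop-1-en-2-yl)-4-[(triethylsilyl)oxy]oct-2-enoate
Product: 14 methyl 2-[(1R,2R,3S,4S,6S)-4-ethenyl-6-hydroxy-4-methyl-3-(prop-1-en-2-yl)-2-[(triethylsilyl)oxy]cyclohexyl]prop-2-enoate
Conditions: SmI2 (2.5 equiv), THF, −78 → −40 °C, slow addition of 13 (0.01 M); pH 7 buffer
Reagents that add atoms: none
Why: Proposed new method: SmI2 reduces the C8 aldehyde to a ketyl radical anion (a carbonyl carbon of reversed polarity) that adds 6-exo-trig to the enoate β-carbon C7, the α-ester radical is reduced to a samarium enolate that expels acetate (E1cB) to give the α-methylene ester, and a chair transition state with the C5 isopropenyl, C6 silyloxy and enoate groups equatorial and the O–Sm group equatorial (an axial one would clash with the axial C10 methyl) sets C7 and C8 all-trans; the closest known reactions are SmI2 ketyl–olefin cyclisations of aldehydes onto α,β-unsaturated esters and β-elimination from samarium enolates.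

**Step 8**
Reactants: 14 methyl 2-[(1R,2R,3S,4S,6S)-4-ethenyl-6-hydroxy-4-methyl-3-(prop-1-en-2-yl)-2-[(triethylsilyl)oxy]cyclohexyl]prop-2-enoate
Product: 16 (1S,2S,3R,4S,5S)-5-ethenyl-3-hydroxy-2-(3-methoxy-3-oxoprop-1-en-2-yl)-5-methyl-4-(prop-1-en-2-yl)cyclohexyl prop-2-enoate, via silyl ether acrylate 15 (not isolated)
Conditions: acryloyl chloride, Et3N, CH2Cl2, −20 °C; then HF·pyridine, THF, 0 °C
Reagents that add atoms: acryloyl chloride, C=CC(=O)Cl
Why: O-acylation of the only free hydroxyl (C8) followed by fluoride cleavage of the triethylsilyl ether at C6, with no stereocentre touched.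

**Step 9**
Reactants: 16 (1S,2S,3R,4S,5S)-5-ethenyl-3-hydroxy-2-(3-methoxy-3-oxoprop-1-en-2-yl)-5-methyl-4-(prop-1-en-2-yl)cyclohexyl prop-2-enoate
Product: 17 (1S,2S,3R,4R,5S)-5-ethenyl-3-hydroxy-4-(3-hydroxyprop-1-en-2-yl)-2-(3-methoxy-3-oxoprop-1-en-2-yl)-5-methylcyclohexyl prop-2-enoate
Conditions: SeO2 (0.3 equiv), t-BuOOH, CH2Cl2, 0 °C → rt
Reagents that add atoms: selenium dioxide, O=[Se]=O (oxygen donor, turned over by tert-butyl hydroperoxide, CC(C)(C)OO)
Why: Selenium dioxide allylic oxidation (ene reaction, then 2,3-sigmatropic shift) hydroxylates the methyl group of the C5 isopropenyl, the only electron-rich alkene with allylic hydrogens, since the vinyl group has none and both acrylates are electron-poor.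

**Step 10**
Reactants: 17 (1S,2S,3R,4R,5S)-5-ethenyl-3-hydroxy-4-(3-hydroxyprop-1-en-2-yl)-2-(3-methoxy-3-oxoprop-1-en-2-yl)-5-methylcyclohexyl prop-2-enoate
Product: 18 elemacarmanin, methyl 2-[(1S,2R,3R,4S,6S)-4-ethenyl-2-hydroxy-6-{[2-(hydroxymethyl)prop-2-enoyl]oxy}-3-(3-hydroxyprop-1-en-2-yl)-4-methylcyclohexyl]prop-2-enoate
Conditions: aq. HCHO (37 %), DABCO, 1,4-dioxane/H2O, rt
Reagents that add atoms: formaldehyde, C=O
Why: Morita–Baylis–Hillman reaction of the β-unsubstituted acrylate ester with formaldehyde installs the hydroxymethyl group, and the α-substituted acrylate at C7 cannot react because it has no α-hydrogen.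

**Compound list**
1 | (2Z)-3-methylpent-2-en-4-yn-1-ol | C#C/C(C)=C\CO | starting material
2 | 3-methylbut-3-enoic acid | CC(=C)CC(=O)O | starting material
3 | (2Z)-3-methylpent-2-en-4-yn-1-yl 3-methylbut-3-enoate | C#C/C(C)=C\COC(=O)CC(C)=C | intermediate
4 | boron ketene acetal of 3 with the (4S,5S)-1,3-bis{[3,5-bis(trifluoromethyl)phenyl]sulfonyl}-4,5-diphenyl-1,3,2-diazaborolidin-2-yl group on oxygen, boryloxy cis to isopropenyl | C#C/C(C)=C\CO/C(=C/C(C)=C)OB1N(S(=O)(=O)c2cc(cc(c2)C(F)(F)F)C(F)(F)F)[C@@H](c2ccccc2)[C@H](c2ccccc2)N1S(=O)(=O)c1cc(cc(c1)C(F)(F)F)C(F)(F)F | intermediate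
5 | (2S,3S)-3-ethenyl-3-methyl-2-(prop-1-en-2-yl)pent-4-ynoic acid | C=C[C@]([C@@H](C(=O)O)C(C)=C)(C)C#C | intermediate
6 | trimethylsilyl (2S,3S)-3-ethenyl-3-methyl-2-(prop-1-en-2-yl)pent-4-ynoate | C=C[C@]([C@@H](C(=O)O[Si](C)(C)C)C(C)=C)(C)C#C | intermediate
7 | (2S,3S)-3-ethenyl-3-methyl-2-(prop-1-en-2-yl)pent-4-ynal | C=C[C@]([C@@H](C=O)C(C)=C)(C)C#C | intermediate
8 | methyl 2-(bromomethyl)prop-2-enoate | C=C(CBr)C(=O)OC | starting material
9 | 1-[2-(methoxycarbonyl)prop-2-en-1-yl]thiolan-1-ium bromide | C=C(C[S+]1CCCC1)C(=O)OC.[Br-] | intermediate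
10 | methyl 2-{(2R,3R)-3-[(3S,4S)-4-ethenyl-2,4-dimethylhex-1-en-5-yn-3-yl]oxiran-2-yl}prop-2-enoate | C=C[C@]([C@@H]([C@H]2O[C@@H]2C(=C)C(=O)OC)C(C)=C)(C)C#C | intermediate
11 | methyl (2E,4S,5S,6S)-2-(acetoxymethyl)-6-ethenyl-4-hydroxy-6-methyl-5-(prop-1-en-2-yl)oct-2-en-7-ynoate | C=C[C@]([C@@H]([C@@H](O)/C=C(\COC(C)=O)C(=O)OC)C(C)=C)(C)C#C | intermediate
12 | methyl (2E,4S,5S,6S)-2-(acetoxymethyl)-6-ethenyl-6-methyl-5-(prop-1-en-2-yl)-4-[(triethylsilyl)oxy]oct-2-en-7-ynoate | C=C[C@]([C@@H]([C@@H](O[Si](CC)(CC)CC)/C=C(\COC(C)=O)C(=O)OC)C(C)=C)(C)C#C | intermediate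
13 | methyl (2E,4S,5S,6S)-2-(acetoxymethyl)-6-ethenyl-6-methyl-8-oxo-5-(prop-1-en-2-yl)-4-[(triethylsilyl)oxy]oct-2-enoate | C=C[C@]([C@@H]([C@@H](O[Si](CC)(CC)CC)/C=C(\COC(C)=O)C(=O)OC)C(C)=C)(C)CC=O | intermediate
14 | methyl 2-[(1R,2R,3S,4S,6S)-4-ethenyl-6-hydroxy-4-methyl-3-(prop-1-en-2-yl)-2-[(triethylsilyl)oxy]cyclohexyl]prop-2-enoate | C=C[C@]1(C)C[C@H](O)[C@@H](C(=C)C(=O)OC)[C@H](O[Si](CC)(CC)CC)[C@H]1C(C)=C | intermediate
15 | (1S,2R,3R,4S,5S)-5-ethenyl-2-(3-methoxy-3-oxoprop-1-en-2-yl)-5-methyl-4-(prop-1-en-2-yl)-3-[(triethylsilyl)oxy]cyclohexyl prop-2-enoate | C=C[C@]1(C)C[C@H](OC(=O)C=C)[C@@H](C(=C)C(=O)OC)[C@H](O[Si](CC)(CC)CC)[C@H]1C(C)=C | intermediate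
16 | (1S,2S,3R,4S,5S)-5-ethenyl-3-hydroxy-2-(3-methoxy-3-oxoprop-1-en-2-yl)-5-methyl-4-(prop-1-en-2-yl)cyclohexyl prop-2-enoate | C=C[C@]1(C)C[C@H](OC(=O)C=C)[C@@H](C(=C)C(=O)OC)[C@H](O)[C@H]1C(C)=C | intermediate
17 | (1S,2S,3R,4R,5S)-5-ethenyl-3-hydroxy-4-(3-hydroxyprop-1-en-2-yl)-2-(3-methoxy-3-oxoprop-1-en-2-yl)-5-methylcyclohexyl prop-2-enoate | C=C[C@]1(C)C[C@H](OC(=O)C=C)[C@@H](C(=C)C(=O)OC)[C@H](O)[C@H]1C(=C)CO | intermediate
18 | elemacarmanin, methyl 2-[(1S,2R,3R,4S,6S)-4-ethenyl-2-hydroxy-6-{[2-(hydroxymethyl)prop-2-enoyl]oxy}-3-(3-hydroxyprop-1-en-2-yl)-4-methylcyclohexyl]prop-2-enoate | C=C[C@]1(C)C[C@H](OC(=O)C(=C)CO)[C@@H](C(=C)C(=O)OC)[C@H](O)[C@H]1C(=C)CO | target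

**Totals**
Total steps: 10. Longest linear sequence: 10 (the route is linear; 1, 2 and 8 are purchased).

**Steps most likely to fail, with fallbacks**

Step 7 (ketyl cyclisation with acetate loss). Possible failures are pinacol coupling, simple reduction of the aldehyde, or the wrong relative configuration. The fallback closes the ring by a two-electron allylmetal addition and sets out from epoxide 10. Ruthenium-catalysed hydration of the alkyne under the step 6 conditions gives the epoxy aldehyde methyl 2-{(2R,3R)-3-[(3S,4S)-4-ethenyl-2,4-dimethyl-6-oxohex-1-en-3-yl]oxiran-2-yl}prop-2-enoate F6. Pd(PPh3)4 with InI in THF then turns the vinyl epoxide into a 2-(methoxycarbonyl)allylindium species (the acrylate β-carbon as nucleophile), which adds to the C8 aldehyde and gives the diol methyl 2-[(1R,2R,3S,4S,6S)-4-ethenyl-2,6-dihydroxy-4-methyl-3-(prop-1-en-2-yl)cyclohexyl]prop-2-enoate F7. Acryloylation of the less hindered C8 hydroxyl (acryloyl chloride, 2,4,6-collidine, −40 °C) gives 16, where the route is rejoined.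

Step 4 (ylide epoxidation of a hindered, epimerisable aldehyde with an acrylate-bearing ylide). The fallback builds the acrylate unit by a Morita–Baylis–Hillman reaction and sets out from aldehyde 7. Felkin–Anh addition of 2-lithio-1,3-dithiane (1,3-dithiane, n-BuLi, THF, −78 °C) gives the dithianyl carbinol (1R,2S,3S)-1-(1,3-dithian-2-yl)-3-ethenyl-3-methyl-2-(prop-1-en-2-yl)pent-4-yn-1-ol F1. Et3SiCl and imidazole give its triethylsilyl ether F2. MeI and CaCO3 in aqueous MeCN release the α-silyloxy aldehyde (2R,3S,4S)-4-ethenyl-4-methyl-3-(prop-1-en-2-yl)-2-[(triethylsilyl)oxy]hex-5-ynal F3. Methyl acrylate and DABCO give the Baylis–Hillman adduct F4 as both carbinol epimers, and Ac2O with DMAP gives the secondary acetate F5. DABCO-catalysed 1,3-transposition of the acetate (SN2′ twice) then gives 12, where the route is rejoined.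

Step 10 (Baylis–Hillman hydroxymethylation on the polyfunctional substrate; slow reaction, lactonisation or acyl migration are the concerns). The fallback brings the acyl group in ready-made. Ethyl 2-(hydroxymethyl)acrylate is silylated (t-BuMe2SiCl, imidazole) to ethyl 2-{[(tert-butyldimethylsilyl)oxy]methyl}prop-2-enoate F8 and saponified with LiOH to 2-{[(tert-butyldimethylsilyl)oxy]methyl}prop-2-enoic acid F9. Setting out from alcohol 14, Yamaguchi esterification with F9 (2,4,6-trichlorobenzoyl chloride, Et3N, DMAP) gives the bis-silyl diester F10. HF·pyridine removes both silyl groups to give the 15-deoxy compound (1S,2S,3R,4S,5S)-5-ethenyl-3-hydroxy-2-(3-methoxy-3-oxoprop-1-en-2-yl)-5-methyl-4-(prop-1-en-2-yl)cyclohexyl 2-(hydroxymethyl)prop-2-enoate F11. The SeO2/t-BuOOH oxidation of step 9 then gives the target 18.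

**Further compounds**
F1 | step 4 | (1R,2S,3S)-1-(1,3-dithian-2-yl)-3-ethenyl-3-methyl-2-(prop-1-en-2-yl)pent-4-yn-1-ol | C=C[C@]([C@@H]([C@@H](O)C1SCCCS1)C(C)=C)(C)C#C
F2 | step 4 | {[(1R,2S,3S)-1-(1,3-dithian-2-yl)-3-ethenyl-3-methyl-2-(prop-1-en-2-yl)pent-4-yn-1-yl]oxy}(triethyl)silane | C=C[C@]([C@@H]([C@@H](O[Si](CC)(CC)CC)C1SCCCS1)C(C)=C)(C)C#C
F3 | step 4 | (2R,3S,4S)-4-ethenyl-4-methyl-3-(prop-1-en-2-yl)-2-[(triethylsilyl)oxy]hex-5-ynal | C=C[C@]([C@@H]([C@@H](O[Si](CC)(CC)CC)C=O)C(C)=C)(C)C#C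
F4 | step 4 | methyl (3RS,4R,5S,6S)-6-ethenyl-3-hydroxy-6-methyl-2-methylidene-5-(prop-1-en-2-yl)-4-[(triethylsilyl)oxy]oct-7-ynoate | C=C[C@]([C@@H]([C@@H](O[Si](CC)(CC)CC)C(O)C(=C)C(=O)OC)C(C)=C)(C)C#C
F5 | step 4 | methyl (3RS,4R,5S,6S)-3-(acetyloxy)-6-ethenyl-6-methyl-2-methylidene-5-(prop-1-en-2-yl)-4-[(triethylsilyl)oxy]oct-7-ynoate | C=C[C@]([C@@H]([C@@H](O[Si](CC)(CC)CC)C(OC(C)=O)C(=C)C(=O)OC)C(C)=C)(C)C#C
F6 | step 7 | methyl 2-{(2R,3R)-3-[(3S,4S)-4-ethenyl-2,4-dimethyl-6-oxohex-1-en-3-yl]oxiran-2-yl}prop-2-enoate | C=C[C@]([C@@H]([C@H]2O[C@@H]2C(=C)C(=O)OC)C(C)=C)(C)CC=O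
F7 | step 7 | methyl 2-[(1R,2R,3S,4S,6S)-4-ethenyl-2,6-dihydroxy-4-methyl-3-(prop-1-en-2-yl)cyclohexyl]prop-2-enoate | C=C[C@]1(C)C[C@H](O)[C@@H](C(=C)C(=O)OC)[C@H](O)[C@H]1C(C)=C
F8 | step 10 | ethyl 2-{[(tert-butyldimethylsilyl)oxy]methyl}prop-2-enoate | C=C(CO[Si](C)(C)C(C)(C)C)C(=O)OCC
F9 | step 10 | 2-{[(tert-butyldimethylsilyl)oxy]methyl}prop-2-enoic acid | C=C(CO[Si](C)(C)C(C)(C)C)C(=O)O
F10 | step 10 | (1S,2R,3R,4S,5S)-5-ethenyl-2-(3-methoxy-3-oxoprop-1-en-2-yl)-5-methyl-4-(prop-1-en-2-yl)-3-[(triethylsilyl)oxy]cyclohexyl 2-{[(tert-butyldimethylsilyl)oxy]methyl}prop-2-enoate | C=C[C@]1(C)C[C@H](OC(=O)C(=C)CO[Si](C)(C)C(C)(C)C)[C@@H](C(=C)C(=O)OC)[C@H](O[Si](CC)(CC)CC)[C@H]1C(C)=C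
F11 | step 10 | (1S,2S,3R,4S,5S)-5-ethenyl-3-hydroxy-2-(3-methoxy-3-oxoprop-1-en-2-yl)-5-methyl-4-(prop-1-en-2-yl)cyclohexyl 2-(hydroxymethyl)prop-2-enoate | C=C[C@]1(C)C[C@H](OC(=O)C(=C)CO)[C@@H](C(=C)C(=O)OC)[C@H](O)[C@H]1C(C)=C
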